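**Plan**

1. Labels: ring A is the sulfated ring (A-1 O-sulfate, A-2 ether oxygen O1, A-3 and A-5 Br, A-4 and A-6 H). Ring B is the central ring (B-1 O1, B-2 ether oxygen O2, B-3 to B-5 Br, B-6 H). Ring C is the 2,4-dibromophenyl group bound to O2 through C-1.
2. Cuts, in retrosynthetic order: the neopentyl mask on the sulfate; the bond from O2 to C-1 (iodonium arylation); the S–O bond at A-1; the C–O bonds at A-1 and B-2 together (two formyl groups, double Baeyer–Villiger); the bond from O1 to B-1 (SNAr); the formyl carbon on B-2 (magnesiation, DMF).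
3. Enabling feature: O1 is flanked by an ortho C–O bond on each ring (at A-1 and at B-2), a 2,2'-oxydiphenol motif. A formyl group on A-1 and on B-2 first serves the fluoride displacement that joins O1 to B-1. Each then gives way to oxygen, its migrating carbon lying ortho to the donor O1.
4. Forward order: ring B is formylated, rings A and B are joined at O1, both aldehydes are oxidised, the oxygen at A-1 is sulfated, ring C is joined at O2, and the sulfate is unmasked. All benzene rings are bought (ring C as 1,3-dibromobenzene and its commercial 4-iodo derivative) and no ring is closed.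
5. Stereochemistry: none to set, since the target has no stereocentre and no configurationally stable axis.

Key step: step 3

Remark on the chemistry: the target is achiral, so no enantiomer has to be selected. It is drawn as the free hydrogen sulfate, so the sodium salt formed on unmasking is protonated in the last work-up.

**Step 1**
Reactants: 1 1,2,3-tribromo-5-fluorobenzene
Product: 3 2,3,4-tribromo-6-fluorobenzaldehyde, via (2,3,4-tribromo-6-fluorophenyl)magnesium chloride 2 (not isolated)
Conditions: TMPMgCl·LiCl (1.1 equiv), THF, −40 °C; DMF, −40 → 0 °C; 1 M HCl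
Reagents that add atoms: N,N-dimethylformamide, CN(C)C=O
Why: Directed ortho-magnesiation with the Knochel–Hauser base removes one of the two symmetry-equivalent protons flanked by F and Br (the most acidic C–H), the covalent C–Mg bond should hold back halogen dance and aryne loss at this temperature, and Bouveault-type formylation with DMF can give only one regioisomer.

**Step 2**
Reactants: 3 2,3,4-tribromo-6-fluorobenzaldehyde; 4 3,5-dibromosalicylaldehyde
Product: 6 3,5-dibromo-2-(3,4,5-tribromo-2-formylphenoxy)benzaldehyde, via potassium 2,4-dibromo-6-formylphenoxide 5 (not isolated)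
Conditions: K2CO3, DMAc, 100 °C
Reagents that add atoms: none
Why: In this SNAr (addition–elimination) the ortho formyl group and the three bromines stabilise the Meisenheimer adduct at B-1, fluoride leaves far faster than the bromides ortho and para to the aldehyde, and the phenol oxygen of 4 becomes O1 so that its formyl group marks A-1.

**Step 3**
Reactants: 6 3,5-dibromo-2-(3,4,5-tribromo-2-formylphenoxy)benzaldehyde
Product: 8 2,3,4-tribromo-6-(2,4-dibromo-6-hydroxyphenoxy)phenol, via 2,3,4-tribromo-6-[2,4-dibromo-6-(formyloxy)phenoxy]phenyl formate 7 (not isolated)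
Conditions: urea·H2O2, (CF3CO)2O, CH2Cl2, 0 °C → rt; then MeOH, cat. HCl, rt
Reagents that add atoms: urea–hydrogen peroxide, OO.NC(N)=O
Why: Trifluoroperacetic acid adds to each formyl carbon to give a tetrahedral Criegee adduct, and in each adduct the aryl carbon (A-1 or B-2) shifts from carbon to the proximal peroxide oxygen as trifluoroacetate leaves, which forms the C–O bond at A-1 and the bond from B-2 to O2 and gives bis-formate 7, which acid-catalysed methanolysis then turns into diol 8. The closest known reaction type is the Baeyer–Villiger (acidic Dakin-type) oxidation of ortho-aryloxy- and ortho-alkoxybenzaldehydes, brominated phenoxybenzaldehydes included, to aryl formates, here run at two sites of one molecule. No ring closes and no stereocentre forms. The selectivity needed is aryl over hydride migration at both aldehydes: each migrating carbon is ortho to the lone-pair donor O1, which stabilises the positive charge that builds up in the migrating ring, the formyl group on B-2 is squeezed between the bromine at B-3 and O1 so that the bulky aryl group should sit antiperiplanar to the O–O bond and strain is released on migration, and the very good leaving group of this peracid in an acidic, water-free medium favours the more cation-like aryl shift. The C–Br bonds, the diaryl ether and the deactivated rings are inert to the peracid, and the phenols stay masked as formates until the oxidant has been washed out, which should prevent over-oxidation.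

**Step 4**
Reactants: 9 neopentyl alcohol (2,2-dimethylpropan-1-ol)
Product: 10 neopentyl chlorosulfate
Conditions: SO2Cl2, pyridine, Et2O, −78 °C → rt
Reagents that add atoms: sulfuryl chloride, O=S(=O)(Cl)Cl
Why: This is the chlorosulfation of an alcohol with sulfuryl chloride and pyridine, in which the neopentyl group blocks the SN2 collapse to the alkyl chloride that erodes other alkyl chlorosulfates.

**Step 5**
Reactants: 8 2,3,4-tribromo-6-(2,4-dibromo-6-hydroxyphenoxy)phenol; 10 neopentyl chlorosulfate
Product: 12 3,5-dibromo-2-(3,4,5-tribromo-2-hydroxyphenoxy)phenyl neopentyl sulfate, via disodium 2,3,4-tribromo-6-(2,4-dibromo-6-oxidophenoxy)phenoxide 11 (not isolated)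
Conditions: NaHMDS (2.1 equiv), THF–DMPU, −78 °C; 10 (1.0 equiv), −78 → 0 °C; 1 M HCl
Reagents that add atoms: none
Why: In this phenol sulfation with a neopentyl chlorosulfate (protected-sulfate method) both phenols are fully deprotonated so that the acidity difference cannot bias the outcome, the phenoxide at A-1, which is the more basic one (only meta-Br) and has a free ortho position (H at A-6), should outrun the phenoxide at B-2, which is weakened by ortho- and para-Br and walled in by the bromine at B-3 and O1, and any sulfuryl transfer between the two oxygens should also end on the ring-A oxygen because the less basic ring-B phenoxide is the better leaving group.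

**Step 6**
Reactants: 13 1,3-dibromobenzene; 14 2,4-dibromo-1-iodobenzene
Product: 17 bis(2,4-dibromophenyl)iodonium trifluoromethanesulfonate, via (2,4-dibromophenyl)(hydroxy)-λ3-iodanyl hydrogen sulfate 15 (not isolated), via bis(2,4-dibromophenyl)iodonium hydrogen sulfate 16 (not isolated)
Conditions: 14, K2S2O8, conc. H2SO4, 0 °C → rt; 13 (1.0 equiv), rt → 40 °C; ice; NaOTf, CH2Cl2–H2O
Reagents that add atoms: sodium trifluoromethanesulfonate, [Na+].[O-]S(=O)(=O)C(F)(F)F
Why: In this Beringer-type diaryliodonium synthesis persulfate in concentrated sulfuric acid oxidises the electron-poor aryl iodide 14 to the aryl-λ3-iodane 15, whose iodine(III) centre substitutes one molecule of the deactivated arene 13 by SEAr at position 4 (para to one bromine and ortho to the other, the carbon that becomes C-1 of ring C), the same aryl-iodine(III)/arene condensation by which polybrominated diphenyliodonium salts form in sulfuric acid, anion metathesis gives the organic-soluble triflate, and a symmetrical salt leaves no choice as to which aryl group is transferred later.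

**Step 7**
Reactants: 12 3,5-dibromo-2-(3,4,5-tribromo-2-hydroxyphenoxy)phenyl neopentyl sulfate; 17 bis(2,4-dibromophenyl)iodonium trifluoromethanesulfonate
Product: 19 3,5-dibromo-2-[3,4,5-tribromo-2-(2,4-dibromophenoxy)phenoxy]phenyl neopentyl sulfate, via potassium 2,3,4-tribromo-6-{2,4-dibromo-6-[(neopentyloxy)sulfonyloxy]phenoxy}phenoxide 18 (not isolated)
Conditions: t-BuOK (1.05 equiv), THF, 0 °C; 17 (1.2 equiv), 40 °C
Reagents that add atoms: none
Why: This metal-free O-arylation of a phenoxide with a diaryliodonium salt (ligand exchange at iodine(III), then ligand coupling at the ipso carbon) spares all aryl bromides because no transition metal is present, is accelerated by the electron-poor ortho-substituted aryl group, is the established entry to di-ortho-substituted polybrominated diaryl ethers, should leave the neopentyl sulfate diester untouched by the weakly basic phenoxide at 40 °C, and releases as the second aryl fragment the same aryl iodide 14 that feeds step 6.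

**Step 8**
Reactants: 19 3,5-dibromo-2-[3,4,5-tribromo-2-(2,4-dibromophenoxy)phenoxy]phenyl neopentyl sulfate
Product: 21 bromoiesol A sulfate (3,5-dibromo-2-[3,4,5-tribromo-2-(2,4-dibromophenoxy)phenoxy]phenyl hydrogen sulfate), via sodium 3,5-dibromo-2-[3,4,5-tribromo-2-(2,4-dibromophenoxy)phenoxy]phenyl sulfate 20 (not isolated)
Conditions: NaN3, DMF, 70 °C; EtOAc, water washes (excess azide removed); cold 1 M HCl wash
Reagents that add atoms: none
Why: SN2 dealkylation of the neopentyl sulfate diester by azide in warm DMF, with the aryl sulfate monoanion as leaving group and the S–O(aryl) bond untouched, should give the sodium salt, and a brief cold acid wash after removal of the excess azide protonates it to the hydrogen sulfate drawn as the target.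

**Compound list**

| No. | Name | SMILES | Role |
|---|---|---|---|
| 1 | 1,2,3-tribromo-5-fluorobenzene | Fc1cc(Br)c(Br)c(Br)c1 | starting material |
| 2 | (2,3,4-tribromo-6-fluorophenyl)magnesium chloride (LiCl complex) | Fc1cc(Br)c(Br)c(Br)c1[Mg]Cl | intermediate |
| 3 | 2,3,4-tribromo-6-fluorobenzaldehyde | O=Cc1c(F)cc(Br)c(Br)c1Br | intermediate |
| 4 | 3,5-dibromosalicylaldehyde | O=Cc1cc(Br)cc(Br)c1O | starting material |
| 5 | potassium 2,4-dibromo-6-formylphenoxide | [K+].[O-]c1c(Br)cc(Br)cc1C=O | intermediate |
| 6 | 3,5-dibromo-2-(3,4,5-tribromo-2-formylphenoxy)benzaldehyde | O=Cc1cc(Br)cc(Br)c1Oc1cc(Br)c(Br)c(Br)c1C=O | intermediate |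
| 7 | 2,3,4-tribromo-6-[2,4-dibromo-6-(formyloxy)phenoxy]phenyl formate | O=COc1cc(Br)cc(Br)c1Oc1cc(Br)c(Br)c(Br)c1OC=O | intermediate |
| 8 | 2,3,4-tribromo-6-(2,4-dibromo-6-hydroxyphenoxy)phenol | Oc1cc(Br)cc(Br)c1Oc1cc(Br)c(Br)c(Br)c1O | intermediate |
| 9 | neopentyl alcohol | CC(C)(C)CO | starting material |
| 10 | neopentyl chlorosulfate | CC(C)(C)COS(=O)(=O)Cl | intermediate |
| 11 | disodium 2,3,4-tribromo-6-(2,4-dibromo-6-oxidophenoxy)phenoxide | [Na+].[Na+].[O-]c1cc(Br)cc(Br)c1Oc1cc(Br)c(Br)c(Br)c1[O-] | intermediate |
| 12 | 3,5-dibromo-2-(3,4,5-tribromo-2-hydroxyphenoxy)phenyl neopentyl sulfate | CC(C)(C)COS(=O)(=O)Oc1cc(Br)cc(Br)c1Oc1cc(Br)c(Br)c(Br)c1O | intermediate |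
| 13 | 1,3-dibromobenzene | Brc1cccc(Br)c1 | starting material |
| 14 | 2,4-dibromo-1-iodobenzene | Brc1ccc(I)c(Br)c1 | starting material |
| 15 | (2,4-dibromophenyl)(hydroxy)-λ3-iodanyl hydrogen sulfate | OI(OS(=O)(=O)O)c1ccc(Br)cc1Br | intermediate |
| 16 | bis(2,4-dibromophenyl)iodonium hydrogen sulfate | OS(=O)(=O)[O-].Brc1ccc([I+]c2ccc(Br)cc2Br)c(Br)c1 | intermediate |
| 17 | bis(2,4-dibromophenyl)iodonium trifluoromethanesulfonate | [O-]S(=O)(=O)C(F)(F)F.Brc1ccc([I+]c2ccc(Br)cc2Br)c(Br)c1 | intermediate |
| 18 | potassium 2,3,4-tribromo-6-{2,4-dibromo-6-[(neopentyloxy)sulfonyloxy]phenoxy}phenoxide | [K+].CC(C)(C)COS(=O)(=O)Oc1cc(Br)cc(Br)c1Oc1cc(Br)c(Br)c(Br)c1[O-] | intermediate |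
| 19 | 3,5-dibromo-2-[3,4,5-tribromo-2-(2,4-dibromophenoxy)phenoxy]phenyl neopentyl sulfate | CC(C)(C)COS(=O)(=O)Oc1cc(Br)cc(Br)c1Oc1cc(Br)c(Br)c(Br)c1Oc1ccc(Br)cc1Br | intermediate |
| 20 | sodium 3,5-dibromo-2-[3,4,5-tribromo-2-(2,4-dibromophenoxy)phenoxy]phenyl sulfate | [Na+].[O-]S(=O)(=O)Oc1cc(Br)cc(Br)c1Oc1cc(Br)c(Br)c(Br)c1Oc1ccc(Br)cc1Br | intermediate |
| 21 | bromoiesol A sulfate | O=S(=O)(O)Oc1cc(Br)cc(Br)c1Oc1cc(Br)c(Br)c(Br)c1Oc1ccc(Br)cc1Br | target |

**Step count**

Total step count: 8. Longest linear sequence: 6 (steps 1, 2, 3, 5, 7, 8). Steps 4 and 6 are side branches of one step each.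

**Steps most likely to fail**

**Step 3.** On these electron-poor rings, above all ring B, hydride migration may compete with aryl migration, so that carboxyl groups arise in place of formates. The oxidation may also stall after the first aldehyde. The fallback sets out from 6 and removes the migrating hydride altogether. MeMgBr (THF, −78 °C) should add to both aldehydes faster than it exchanges any bromine. This gives 1-{3,5-dibromo-2-[3,4,5-tribromo-2-(1-hydroxyethyl)phenoxy]phenyl}ethanol F1 as a mixture of diastereomers. Dess–Martin periodinane erases both carbinol centres to give 1-[2-(2-acetyl-3,4,5-tribromophenoxy)-3,5-dibromophenyl]ethanone F2. Baeyer–Villiger oxidation of this bis(aryl methyl ketone) with trifluoroperacetic acid, where aryl outranks methyl, gives 2-(2-acetoxy-3,4,5-tribromophenoxy)-3,5-dibromophenyl acetate F3. Acid-catalysed methanolysis comes back to the route at 8.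

**Step 5.** Site selectivity between the two phenoxides may be poor, and double sulfation may occur. The fallback sets out from 8 and moves the sulfation to the end. TIPSCl and imidazole in DMF should silylate only the open ring-A hydroxyl, and mis-silylated material can be recycled with fluoride. The product is 2,3,4-tribromo-6-[2,4-dibromo-6-(triisopropylsilyloxy)phenoxy]phenol F4. Arylation of its ring-B phenoxide with 17 (t-BuOK, THF, 40 °C) gives {3,5-dibromo-2-[3,4,5-tribromo-2-(2,4-dibromophenoxy)phenoxy]phenoxy}triisopropylsilane F5. TBAF then gives the free phenol 3,5-dibromo-2-[3,4,5-tribromo-2-(2,4-dibromophenoxy)phenoxy]phenol F6, which has a single hydroxyl group. SO3·pyridine in pyridine followed by sodium exchange (aq. NaHCO3) comes back to the route at 20.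

**Step 2.** Addition of the weakly nucleophilic, doubly ortho-substituted phenoxide may be sluggish. At forcing temperature, ether exchange at the aldehyde-activated, oxygen-bearing carbon of ring A or displacement of a bromide may set in. The fallback sets out from 3 and uses the far more nucleophilic, unhindered phenoxide of commercial salicylaldehyde (K2CO3, DMF, 80 °C). This SNAr gives 2-(3,4,5-tribromo-2-formylphenoxy)benzaldehyde F7. Two-fold electrophilic bromination with NBS (2.1 equiv) in conc. H2SO4 then places bromine at the two ring-A positions ortho and para to the ether oxygen, both of which are meta to the formyl group. The only C–H of the much more deactivated ring B should be left alone. This comes back to the route at 6.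

**Further compounds**
F1 | step 3 | 1-{3,5-dibromo-2-[3,4,5-tribromo-2-(1-hydroxyethyl)phenoxy]phenyl}ethanol (mixture of diastereomers, centres erased in the next operation) | CC(O)c1cc(Br)cc(Br)c1Oc1cc(Br)c(Br)c(Br)c1C(C)O
F2 | step 3 | 1-[2-(2-acetyl-3,4,5-tribromophenoxy)-3,5-dibromophenyl]ethanone | CC(=O)c1cc(Br)cc(Br)c1Oc1cc(Br)c(Br)c(Br)c1C(C)=O
F3 | step 3 | 2-(2-acetoxy-3,4,5-tribromophenoxy)-3,5-dibromophenyl acetate | CC(=O)Oc1cc(Br)cc(Br)c1Oc1cc(Br)c(Br)c(Br)c1OC(C)=O
F4 | step 5 | 2,3,4-tribromo-6-[2,4-dibromo-6-(triisopropylsilyloxy)phenoxy]phenol | CC(C)[Si](C(C)C)(C(C)C)Oc1cc(Br)cc(Br)c1Oc1cc(Br)c(Br)c(Br)c1O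
F5 | step 5 | {3,5-dibromo-2-[3,4,5-tribromo-2-(2,4-dibromophenoxy)phenoxy]phenoxy}triisopropylsilane | CC(C)[Si](C(C)C)(C(C)C)Oc1cc(Br)cc(Br)c1Oc1cc(Br)c(Br)c(Br)c1Oc1ccc(Br)cc1Br
F6 | step 5 | 3,5-dibromo-2-[3,4,5-tribromo-2-(2,4-dibromophenoxy)phenoxy]phenol | Oc1cc(Br)cc(Br)c1Oc1cc(Br)c(Br)c(Br)c1Oc1ccc(Br)cc1Br
F7 | step 2 | 2-(3,4,5-tribromo-2-formylphenoxy)benzaldehyde | O=Cc1ccccc1Oc1cc(Br)c(Br)c(Br)c1C=O
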